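**Plan**

1. Numbering used below (xenicane): O2–C1H2–C11a–C11(=CH2)–C10–C9–C8–C7(Me)–C6–C5–C4a–C4–C3(=O)–O2, with the epoxide on C7–C8 and the side chain on C4.
2. Retrosynthesis, in order: the C4 side chain is removed (Michael/Wittig on an α-sulfonyl lactone; the sulfone is a helper); the lactone C1–O bond and C11=CH2 (from a C11 ketone) are opened; the C3 acid and the C11 ketone are joined through one helper CH into a cyclohexenone; C3–C4 and C4a–C11a are then cut together as a [4+2] retron; the acyclic triene is cut at C4=C4a, C5–C6, C10–C11 and C11a–C1.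
3. Enabling feature: C3 (lactone C=O) and C11 (the C=CH2 carbon) are both carbonyl-level carbons flanking the C11a–C4a bond. Linking them by one CH turns the δ-lactone plus nine-membered ring into a cyclohexene bridged 1,3 by C5–C10 (bicyclo[6.3.1], bridgehead alkene). That is the type 2 intramolecular Diels–Alder adduct of a C3=CH–C11=C11a diene tethered at C11 to a C4=C4a vinyl sulfone.
4. Forward: the chain is built by carbocupration, Sharpless epoxidation, allylation and cross-metathesis. The cycloaddition closes the cyclohexene and the nine-membered ring at once. Enone ozonolysis then excises the helper carbon (C11 ketone, C3 acid), followed by methylenation, lactonisation, side-chain attachment and desulfonylation.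
5. Stereochemistry: C7/C8 from Sharpless epoxidation (L-(+)-diethyl tartrate). C4a/C11a trans from the (E)-diene and the endo-bound tether, with their absolute sense relayed from the epoxide through the fold of the tether. C4 by kinetic protonation of the lactone enolate. Side-chain (E) geometry from a stabilised ylide.

Key step: step 13

Remark (assumption): silyl dienol ether 19 is drawn as its (1E) isomer. The C3 stereocentre it creates in step 13 is destroyed in step 15, so (1Z) material should only react more slowly.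

**Route**

Step 1
Reactants: 1 but-3-yn-1-ol
Product: 2 1-[(but-3-yn-1-yloxy)methyl]-4-methoxybenzene
Conditions: NaH, 4-methoxybenzyl chloride, Bu4NI (cat.), THF, 0 °C to rt
Reagents that add atoms: 4-methoxybenzyl chloride, COc1ccc(CCl)cc1
Why: Williamson etherification of the alkoxide (the alkyne C–H is not touched by NaH at this temperature) installs a PMB ether that can later be removed oxidatively without acid.

Step 2
Reactants: 3 5-bromo-2-methylpent-2-ene
Product: 4 (2E)-5-bromo-2-methylpent-2-en-1-ol
Conditions: SeO2 (cat.), t-BuOOH, salicylic acid (cat.), CH2Cl2, rt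
Reagents that add atoms: tert-butyl hydroperoxide, CC(C)(C)OO
Why: SeO2-catalysed allylic oxidation (ene reaction then [2,3]-sigmatropic shift) attacks the methyl group trans to the chain of a trisubstituted alkene, so the (E)-allylic alcohol should form.

Step 3
Reactants: 4 (2E)-5-bromo-2-methylpent-2-en-1-ol
Product: 5 {[(2E)-5-bromo-2-methylpent-2-en-1-yl]oxy}(tert-butyl)dimethylsilane
Conditions: t-BuMe2SiCl, imidazole, CH2Cl2, rt
Reagents that add atoms: tert-butyldimethylsilyl chloride, CC(C)(C)[Si](C)(C)Cl
Why: Standard silylation masks the allylic alcohol so that the bromide can be converted into an organometallic reagent.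

Step 4
Reactants: 5 {[(2E)-5-bromo-2-methylpent-2-en-1-yl]oxy}(tert-butyl)dimethylsilane; 2 1-[(but-3-yn-1-yloxy)methyl]-4-methoxybenzene
Product: 9 vinyl iodide tert-butyl({(2E,6E)-7-iodo-6-[2-(4-methoxybenzyloxy)ethyl]-2-methylhepta-2,6-dien-1-yl}oxy)dimethylsilane, via Grignard reagent 6 (not isolated), via alkylcopper 7 (not isolated), via alkenylcopper 8 (not isolated)
Conditions: Mg, Et2O; CuBr·SMe2, Et2O/Me2S, −45 °C; 2, −25 °C; I2, −40 to 0 °C
Reagents that add atoms: iodine, II
Why: Normant carbocupration adds the alkylcopper syn across the terminal alkyne (chain to the internal carbon C11, copper to C11a), and iodinolysis with retention fixes the trisubstituted alkene with the future C1 cis to the C10 chain.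

Step 5
Reactants: 9 vinyl iodide
Product: 11 (2E,6E)-1-(tert-butyldimethylsilyloxy)-6-[2-(4-methoxybenzyloxy)ethyl]-2-methyl-8-(triisopropylsilyloxy)octa-2,6-diene, via alkenyllithium 10 (not isolated)
Conditions: t-BuLi (2.1 equiv), Et2O, −78 °C; then (i-Pr)3SiOCH2Cl, −78 °C to rt
Reagents that add atoms: (triisopropylsiloxy)methyl chloride, CC(C)[Si](C(C)C)(C(C)C)OCCl
Why: Iodine–lithium exchange proceeds with retention and the alkenyllithium is alkylated (SN2) by the α-chloro ether, which delivers C1 already carrying its TIPS ether.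

Step 6
Reactants: 11 bis-silyl ether
Product: 12 (2E,6E)-6-[2-(4-methoxybenzyloxy)ethyl]-2-methyl-8-(triisopropylsilyloxy)octa-2,6-dien-1-ol
Conditions: PPTS (cat.), MeOH, rt
Reagents that add atoms: none
Why: Mild acid methanolysis cleaves the primary tert-butyldimethylsilyl ether much faster than the bulkier triisopropylsilyl ether and leaves the PMB ether alone.

Step 7
Reactants: 12 allylic alcohol
Product: 13 [(2S,3S)-3-{(3E)-3-[2-(4-methoxybenzyloxy)ethyl]-5-(triisopropylsilyloxy)pent-3-en-1-yl}-2-methyloxiran-2-yl]methanol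
Conditions: Ti(OiPr)4 (cat.), L-(+)-diethyl tartrate (cat.), t-BuOOH, 4 Å molecular sieves, CH2Cl2, −20 °C
Reagents that add atoms: tert-butyl hydroperoxide, CC(C)(C)OO
Why: Sharpless asymmetric epoxidation of the (E)-2-methyl-2-alken-1-ol with the L-(+)-tartrate should deliver oxygen to the face that gives the (2S,3S)-epoxide (C7 S, C8 S), while the other trisubstituted alkene has no free allylic hydroxyl and is not touched.

Step 8
Reactants: 13 epoxy alcohol
Product: 15 (2S,3S)-2-(but-3-en-1-yl)-3-{(3E)-3-[2-(4-methoxybenzyloxy)ethyl]-5-(triisopropylsilyloxy)pent-3-en-1-yl}-2-methyloxirane, via epoxy triflate 14 (not isolated)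
Conditions: Tf2O, 2,6-lutidine, CH2Cl2, −78 °C; then allylMgBr, CuBr·SMe2 (cat.), Et2O, −78 °C
Reagents that add atoms: allylmagnesium bromide, C=CC[Mg]Br
Why: The primary triflate is displaced (copper-assisted SN2) by the allyl nucleophile at −78 °C faster than the epoxide is opened, which forms C5–C6 and keeps both epoxide centres.

Step 9
Reactants: 15 epoxy alkene
Product: 16 (2S,3S)-3-{(3E)-3-[2-(4-methoxybenzyloxy)ethyl]-5-(triisopropylsilyloxy)pent-3-en-1-yl}-2-methyl-2-[(3E)-4-(phenylsulfonyl)but-3-en-1-yl]oxirane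
Conditions: phenyl vinyl sulfone (3 equiv), second-generation Grubbs catalyst (H2IMes)(PCy3)Cl2Ru=CHPh (5 mol %), CH2Cl2, 40 °C
Reagents that add atoms: phenyl vinyl sulfone, C=CS(=O)(=O)c1ccccc1
Why: Olefin cross-metathesis of the monosubstituted alkene with phenyl vinyl sulfone should give the (E)-alkenyl sulfone, while the trisubstituted alkene is too hindered to take part.

Step 10
Reactants: 16 PMB ether
Product: 17 (3E)-3-(2-{(2S,3S)-3-methyl-3-[(3E)-4-(phenylsulfonyl)but-3-en-1-yl]oxiran-2-yl}ethyl)-5-(triisopropylsilyloxy)pent-3-en-1-ol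
Conditions: DDQ, CH2Cl2/pH 7 buffer, 0 °C
Reagents that add atoms: none
Why: Oxidative cleavage of the PMB ether under buffered conditions frees the primary alcohol without acid, so the trisubstituted epoxide, the silyl ether and the vinyl sulfone should survive.

Step 11
Reactants: 17 homoallylic alcohol
Product: 18 (3E)-3-(2-{(2S,3S)-3-methyl-3-[(3E)-4-(phenylsulfonyl)but-3-en-1-yl]oxiran-2-yl}ethyl)-5-(triisopropylsilyloxy)pent-3-enal
Conditions: Dess–Martin periodinane, NaHCO3, CH2Cl2, 0 °C
Reagents that add atoms: none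
Why: Buffered Dess–Martin oxidation gives the β,γ-unsaturated aldehyde without base, so the C11=C11a double bond should stay in place with its geometry.

Step 12
Reactants: 18 β,γ-unsaturated aldehyde
Product: 19 (2S,3S)-2-methyl-2-[(3E)-4-(phenylsulfonyl)but-3-en-1-yl]-3-{(3E)-3-[(E)-2-(triethylsilyloxy)ethenyl]-5-(triisopropylsilyloxy)pent-3-en-1-yl}oxirane
Conditions: Et3SiOTf, Et3N, CH2Cl2, −78 °C
Reagents that add atoms: triethylsilyl trifluoromethanesulfonate, CC[Si](CC)(CC)OS(=O)(=O)C(F)(F)F
Why: Soft enolisation of the doubly activated α-CH2 and O-silylation give the conjugated 1-silyloxy diene with the C11=C11a geometry unchanged, under conditions too weakly basic to isomerise the vinyl sulfone.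

Step 13
Reactants: 19 triene
Product: 20 cycloadduct 4,5-epoxy-5-methyl-9-(phenylsulfonyl)-10-(triethylsilyloxy)-12-[(triisopropylsilyloxy)methyl]bicyclo[6.3.1]dodec-1(11)-ene (H-4a and H-11a trans)
Conditions: toluene (2 mM), BHT (cat.), N,O-bis(trimethylsilyl)acetamide (0.2 equiv), sealed tube, 160 °C
Reagents that add atoms: none
Why: Heating the triene at high dilution should bring the (E)-vinyl sulfone (C4=C4a) under the 1-silyloxy diene (C3=CH–C11=C11a) in a concerted, suprafacial [4+2] cycloaddition; the closest known reaction type is the type 2 intramolecular Diels–Alder reaction of 2-tethered dienes, which gives bicyclo[4.3.1] and bicyclo[5.3.1] bridgehead alkenes, so the six-atom tether here is an extension of that precedent. The cyclohexene closes as the ring of the cycloadduct, and because the tether leaves C11 (diene C2) and ends on C4a, the nine-membered carbocycle closes in the same event as the 1,3-bridge of a bicyclo[6.3.1] system whose bridgehead alkene is unstrained at this ring size. C11a takes its configuration from the (E)-geometry of C11=C11a (CH2OSi outside) and C4a from the tether, which can reach C11 only from the endo side, so H-4a and H-11a end up trans as in the target; C3 and C4 form as drawn but are erased later. The absolute sense (which diene face is used) is relayed from the trans-epoxide, whose chain should span C11 and C4a only in the crown-like fold of caryophyllene-oxide-type nine-membered rings, with the epoxide oxygen and the C7 methyl group on the outside. Regioselectivity (C11a to C4a, C3 to C4) is secured twice: the oxygen on C3 makes C11a the nucleophilic diene terminus and the sulfone makes C4a the electrophilic carbon, and the tether allows only this 1,3-bridged mode. The selectivity still needed is facial, and ring closure must outrun intermolecular cycloaddition, hence the dilution and the silyl scavenger.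

Step 14
Reactants: 20 cycloadduct
Product: 21 allylic alcohol (C3–OH) 4,5-epoxy-5-methyl-9-(phenylsulfonyl)-12-[(triisopropylsilyloxy)methyl]bicyclo[6.3.1]dodec-1(11)-en-10-ol
Conditions: Bu4NF, AcOH (1:1), THF, 0 °C
Reagents that add atoms: none
Why: Buffered fluoride cleaves the secondary triethylsilyl ether selectively, leaving the triisopropylsilyl ether on C1 and avoiding base-induced elimination next to the sulfone.

Step 15
Reactants: 21 allylic alcohol
Product: 22 bridgehead enone (C3 ketone conjugated with C11=CH) 4,5-epoxy-5-methyl-9-(phenylsulfonyl)-12-[(triisopropylsilyloxy)methyl]bicyclo[6.3.1]dodec-1(11)-en-10-one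
Conditions: Dess–Martin periodinane, NaHCO3, CH2Cl2, rt
Reagents that add atoms: none
Why: Oxidation of the secondary allylic alcohol gives the cyclohexenone, a β-keto sulfone that should stay largely in its keto form and so offers only the enone C=C to ozone.

Step 16
Reactants: 22 bridgehead enone
Product: 24 keto acid 2-(phenylsulfonyl)-2-{5,6-epoxy-6-methyl-2-oxo-9-[(triisopropylsilyloxy)methyl]cyclononyl}acetic acid (xenicane C11 ketone and C3 acid), via keto glyoxal 23 (not isolated)
Conditions: O3, CH2Cl2/MeOH, −78 °C; then 30% H2O2, NaHCO3, THF/H2O, 0 °C to rt; acidify to pH 4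
Reagents that add atoms: ozone, O=[O+][O-]; hydrogen peroxide, OO
Why: Ozonolysis cleaves the only C=C (the enone) to the C11 ketone and an α-keto aldehyde, which peroxide cleaves to the C3 carboxylic acid with loss of the helper carbon as formic acid (the classical degradation of cyclic enones to keto acids), the epoxide being inert to both oxidants.

Step 17
Reactants: 24 keto acid
Product: 25 methylene acid 2-(phenylsulfonyl)-2-{5,6-epoxy-6-methyl-2-methylidene-9-[(triisopropylsilyloxy)methyl]cyclononyl}acetic acid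
Conditions: Ph3PCH3Br, KOtBu (4 equiv of ylide), THF, 0 °C to rt
Reagents that add atoms: methylenetriphenylphosphorane, C=P(c1ccccc1)(c1ccccc1)c1ccccc1
Why: Wittig methylenation of the nine-membered ketone (as used on epoxy ketones of the caryophyllane series) is run before lactonisation, while the C1 oxygen is still a poor leaving group and the acid is protected as its carboxylate.

Step 18
Reactants: 25 methylene acid
Product: 27 α-sulfonyl lactone (4-phenylsulfonyl-7,8-epoxy-11-methylidene δ-lactone lacking the C4 side chain), via hydroxy acid 26 (not isolated)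
Conditions: Bu4NF, THF, rt; then EDC·HCl, DMAP (cat.), CH2Cl2, 0 °C to rt
Reagents that add atoms: none
Why: Fluoride frees the C1 hydroxyl and carbodiimide activation closes the six-membered lactone (6-exo-trig acyl substitution), which is strongly favoured for a δ-hydroxy acid.

Step 19
Reactants: 27 α-sulfonyl lactone
Product: 28 aldehyde (C4 bearing PhSO2 and CH2CH2CHO)
Conditions: acrolein (1.5 equiv), Et3N (cat.), MeCN, 0 °C
Reagents that add atoms: acrolein, C=CC=O
Why: The soft carbanion of the α-sulfonyl lactone adds to acrolein in a base-catalysed Michael reaction under conditions too mild to disturb the lactone or the epoxide; the configuration of the new quaternary centre does not matter because the sulfone is removed later.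

Step 20
Reactants: 28 aldehyde
Product: 29 enoate sulfone (4-phenylsulfonyl derivative of the target)
Conditions: Ph3P=C(Me)CO2Me, CH2Cl2, rt
Reagents that add atoms: methyl 2-(triphenylphosphoranylidene)propanoate, COC(=O)C(C)=P(c1ccccc1)(c1ccccc1)c1ccccc1
Why: The stabilised ylide reacts only with the aldehyde (Wittig reaction) and should give the (E)-2-methyl enoate of the side chain.

Step 21
Reactants: 29 enoate sulfone
Product: 31 acalycixeniolide H, via samarium enolate 30 (not isolated)
Conditions: SmI2 (2.5 equiv), THF/MeOH, −78 °C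
Reagents that add atoms: none
Why: Single-electron reduction cleaves the C–S bond α to the lactone carbonyl to a trivalent samarium enolate, and kinetic protonation from the less hindered face (syn to H-4a, anti to the C5 methylene of the trans-fused system) should set C4 as in the target while the enoate and epoxide are left alone at this temperature.

**Compound list**

1 | but-3-yn-1-ol | C#CCCO | starting material
2 | 1-[(but-3-yn-1-yloxy)methyl]-4-methoxybenzene | C#CCCOCc1ccc(OC)cc1 | intermediate
3 | 5-bromo-2-methylpent-2-ene | CC(C)=CCCBr | starting material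
4 | (2E)-5-bromo-2-methylpent-2-en-1-ol | OC/C(C)=C/CCBr | intermediate
5 | {[(2E)-5-bromo-2-methylpent-2-en-1-yl]oxy}(tert-butyl)dimethylsilane | CC(C)(C)[Si](C)(C)OC/C(C)=C/CCBr | intermediate
6 | Grignard reagent: bromo[(3E)-5-(tert-butyldimethylsilyloxy)-4-methylpent-3-en-1-yl]magnesium | CC(C)(C)[Si](C)(C)OC/C(C)=C/CC[Mg]Br | intermediate
7 | alkylcopper: [(3E)-5-(tert-butyldimethylsilyloxy)-4-methylpent-3-en-1-yl]copper (MgBr2 complex) | CC(C)(C)[Si](C)(C)OC/C(C)=C/CC[Cu] | intermediate
8 | alkenylcopper: syn adduct of 7 and 2, copper on C11a cis to the C10 chain | [Cu]/C=C(/CCOCc1ccc(OC)cc1)CC/C=C(\C)CO[Si](C)(C)C(C)(C)C | intermediate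
9 | vinyl iodide: tert-butyl({(2E,6E)-7-iodo-6-[2-(4-methoxybenzyloxy)ethyl]-2-methylhepta-2,6-dien-1-yl}oxy)dimethylsilane | I/C=C(/CCOCc1ccc(OC)cc1)CC/C=C(\C)CO[Si](C)(C)C(C)(C)C | intermediate
10 | alkenyllithium from 9 (Li in place of I, same geometry) | [Li]/C=C(/CCOCc1ccc(OC)cc1)CC/C=C(\C)CO[Si](C)(C)C(C)(C)C | intermediate
11 | (2E,6E)-1-(tert-butyldimethylsilyloxy)-6-[2-(4-methoxybenzyloxy)ethyl]-2-methyl-8-(triisopropylsilyloxy)octa-2,6-diene | CC(C)[Si](C(C)C)(C(C)C)OC/C=C(/CCOCc1ccc(OC)cc1)CC/C=C(\C)CO[Si](C)(C)C(C)(C)C | intermediate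
12 | (2E,6E)-6-[2-(4-methoxybenzyloxy)ethyl]-2-methyl-8-(triisopropylsilyloxy)octa-2,6-dien-1-ol | CC(C)[Si](C(C)C)(C(C)C)OC/C=C(/CCOCc1ccc(OC)cc1)CC/C=C(\C)CO | intermediate
13 | [(2S,3S)-3-{(3E)-3-[2-(4-methoxybenzyloxy)ethyl]-5-(triisopropylsilyloxy)pent-3-en-1-yl}-2-methyloxiran-2-yl]methanol | CC(C)[Si](C(C)C)(C(C)C)OC/C=C(/CCOCc1ccc(OC)cc1)CC[C@@H]1O[C@@]1(C)CO | intermediate
14 | epoxy triflate: trifluoromethanesulfonate of 13 | CC(C)[Si](C(C)C)(C(C)C)OC/C=C(/CCOCc1ccc(OC)cc1)CC[C@@H]1O[C@@]1(C)COS(=O)(=O)C(F)(F)F | intermediate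
15 | (2S,3S)-2-(but-3-en-1-yl)-3-{(3E)-3-[2-(4-methoxybenzyloxy)ethyl]-5-(triisopropylsilyloxy)pent-3-en-1-yl}-2-methyloxirane | CC(C)[Si](C(C)C)(C(C)C)OC/C=C(/CCOCc1ccc(OC)cc1)CC[C@@H]1O[C@@]1(C)CCC=C | intermediate
16 | (2S,3S)-3-{(3E)-3-[2-(4-methoxybenzyloxy)ethyl]-5-(triisopropylsilyloxy)pent-3-en-1-yl}-2-methyl-2-[(3E)-4-(phenylsulfonyl)but-3-en-1-yl]oxirane | CC(C)[Si](C(C)C)(C(C)C)OC/C=C(/CCOCc1ccc(OC)cc1)CC[C@@H]1O[C@@]1(C)CC/C=C/S(=O)(=O)c1ccccc1 | intermediate
17 | (3E)-3-(2-{(2S,3S)-3-methyl-3-[(3E)-4-(phenylsulfonyl)but-3-en-1-yl]oxiran-2-yl}ethyl)-5-(triisopropylsilyloxy)pent-3-en-1-ol | CC(C)[Si](C(C)C)(C(C)C)OC/C=C(/CCO)CC[C@@H]1O[C@@]1(C)CC/C=C/S(=O)(=O)c1ccccc1 | intermediate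
18 | (3E)-3-(2-{(2S,3S)-3-methyl-3-[(3E)-4-(phenylsulfonyl)but-3-en-1-yl]oxiran-2-yl}ethyl)-5-(triisopropylsilyloxy)pent-3-enal | CC(C)[Si](C(C)C)(C(C)C)OC/C=C(/CC=O)CC[C@@H]1O[C@@]1(C)CC/C=C/S(=O)(=O)c1ccccc1 | intermediate
19 | triene: (2S,3S)-2-methyl-2-[(3E)-4-(phenylsulfonyl)but-3-en-1-yl]-3-{(3E)-3-[(E)-2-(triethylsilyloxy)ethenyl]-5-(triisopropylsilyloxy)pent-3-en-1-yl}oxirane | CC[Si](CC)(CC)O/C=C/C(=C/CO[Si](C(C)C)(C(C)C)C(C)C)CC[C@@H]1O[C@@]1(C)CC/C=C/S(=O)(=O)c1ccccc1 | intermediate
20 | cycloadduct: 4,5-epoxy-5-methyl-9-(phenylsulfonyl)-10-(triethylsilyloxy)-12-[(triisopropylsilyloxy)methyl]bicyclo[6.3.1]dodec-1(11)-ene; H-4a/H-11a trans, CH2OSi cis to the C5 bridge carbon, PhSO2 trans to OSiEt3 | CC(C)[Si](C(C)C)(C(C)C)OC[C@H]1C2=C[C@@H](O[Si](CC)(CC)CC)[C@H](S(=O)(=O)c3ccccc3)[C@H]1CC[C@]4(C)O[C@H]4CC2 | intermediate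
21 | allylic alcohol: 10-hydroxy analogue of 20 (C3–OH) | CC(C)[Si](C(C)C)(C(C)C)OC[C@H]1C2=C[C@@H](O)[C@H](S(=O)(=O)c3ccccc3)[C@H]1CC[C@]4(C)O[C@H]4CC2 | intermediate
22 | bridgehead enone: 10-oxo analogue of 21 (C3 ketone; C4 epimerisable) | CC(C)[Si](C(C)C)(C(C)C)OC[C@H]1C2=CC(=O)[C@H](S(=O)(=O)c3ccccc3)[C@H]1CC[C@]4(C)O[C@H]4CC2 | intermediate
23 | keto glyoxal: nine-membered C11 ketone with a CH(SO2Ph)C(=O)CHO chain on C4a | CC(C)[Si](C(C)C)(C(C)C)OC[C@H]1C(=O)CC[C@@H]2O[C@@]2(C)CC[C@@H]1[C@@H](S(=O)(=O)c1ccccc1)C(=O)C=O | intermediate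
24 | keto acid: 2-(phenylsulfonyl)-2-{5,6-epoxy-6-methyl-2-oxo-9-[(triisopropylsilyloxy)methyl]cyclononyl}acetic acid | CC(C)[Si](C(C)C)(C(C)C)OC[C@H]1C(=O)CC[C@@H]2O[C@@]2(C)CC[C@@H]1[C@@H](S(=O)(=O)c1ccccc1)C(=O)O | intermediate
25 | methylene acid: 2-methylidene analogue of 24 | CC(C)[Si](C(C)C)(C(C)C)OC[C@H]1C(=C)CC[C@@H]2O[C@@]2(C)CC[C@@H]1[C@@H](S(=O)(=O)c1ccccc1)C(=O)O | intermediate
26 | hydroxy acid: 25 without the silyl group | OC[C@H]1C(=C)CC[C@@H]2O[C@@]2(C)CC[C@@H]1[C@@H](S(=O)(=O)c1ccccc1)C(=O)O | intermediate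
27 | α-sulfonyl lactone: target skeleton with PhSO2 and H on C4 instead of the side chain | C=C1CC[C@@H]2O[C@@]2(C)CC[C@@H]2[C@@H](S(=O)(=O)c3ccccc3)C(=O)OC[C@@H]12 | intermediate
28 | aldehyde: C4 bearing PhSO2 and CH2CH2CHO | C=C1CC[C@@H]2O[C@@]2(C)CC[C@@H]2[C@](CCC=O)(S(=O)(=O)c3ccccc3)C(=O)OC[C@@H]12 | intermediate
29 | enoate sulfone: 4-(phenylsulfonyl)acalycixeniolide H | C=C1CC[C@@H]2O[C@@]2(C)CC[C@@H]2[C@](CC/C=C(\C)C(=O)OC)(S(=O)(=O)c3ccccc3)C(=O)OC[C@@H]12 | intermediate
30 | trivalent samarium enolate of the lactone | C=C1CC[C@@H]2O[C@@]2(C)CC[C@@H]2C(CC/C=C(\C)C(=O)OC)=C(O[Sm](I)I)OC[C@@H]12 | intermediate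
31 | acalycixeniolide H | C=C1CC[C@@H]2O[C@@]2(C)CC[C@@H]2[C@H](CC/C=C(\C)C(=O)OC)C(=O)OC[C@@H]12 | target

**Step count and risks**

Total steps: 21. Longest linear sequence: 20 steps (3 to 31 through steps 2 to 21).

Steps most likely to fail:

1. Step 13. The six-atom tether may not fold the vinyl sulfone under the diene fast enough, so that intermolecular cycloaddition and thermal loss of the silyl dienol ether compete; the remote epoxide may also bias the two diene faces too weakly.

2. Step 17. The basic ylide may enolise the hindered nine-membered ketone instead of adding to it, with epimerisation at C11a or β-elimination of the C1 oxygen. Fallback: a non-basic titanium-based methylenation on the ester. It sets out from keto acid 24, which is esterified with Me3SiCHN2 in toluene/MeOH to methyl ester F1. Zn, CH2Br2 and TiCl4 in THF (Lombardo reagent, which methylenates ketones in the presence of esters) then give methylene ester F2. Bu4NF in THF removes the silyl group and the alkoxide closes the lactone with loss of methanol, returning to the route at lactone 27.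

3. Step 21. Protonation of the samarium enolate may show poor facial selectivity, or the product may equilibrate to the C4 epimer. Fallback: hydrogen-atom transfer instead of protonation. It sets out from enoate sulfone 29. Bu3SnH or (Me3Si)3SiH with AIBN in benzene at 80 °C cleaves the C–S bond homolytically (radical desulfonylation of α-sulfonyl esters), and the bulky hydride delivers hydrogen to the lactone radical from the open face syn to H-4a. It comes back to the route at 31 (no new compound; F0).

Further compounds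
F1 | step 17 | methyl ester of keto acid 24 | CC(C)[Si](C(C)C)(C(C)C)OC[C@H]1C(=O)CC[C@@H]2O[C@@]2(C)CC[C@@H]1[C@@H](S(=O)(=O)c1ccccc1)C(=O)OC
F2 | step 17 | methyl ester of methylene acid 25 | CC(C)[Si](C(C)C)(C(C)C)OC[C@H]1C(=C)CC[C@@H]2O[C@@]2(C)CC[C@@H]1[C@@H](S(=O)(=O)c1ccccc1)C(=O)OC
F0 | step 21 | none | none
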